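**Retrosynthetic overview**
- C7=C8 (key bond): intermolecular aldol of the lithium dienolate of a 2-chloro-4-silyloxy-4-octenylcyclopentenone with methyl (Z)-7-oxohept-5-enoate, then E1cB dehydration and desilylation.
- C10–Cl: from the enone by nucleophilic epoxidation, chloride opening at the α-carbon and dehydration.
- C12 stereocentre: face-selective 1,2-aldol addition of ethyl lithioacetate to (R)-4-silyloxycyclopentenone (anti to OTBS), then desilylation and allylic oxidation (1,4-carbonyl transposition).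
- Side chains: 14Z by Wittig olefination of the derived aldehyde; 5Z enal from hex-5-ynoic acid by hydroxymethylation, Lindlar reduction and MnO2 oxidation.
- Rings: no ring is formed; the single five-membered ring is carried through from the starting enone.

Assumption: (R)-4-[(tert-butyldimethylsilyl)oxy]cyclopent-2-en-1-one (the standard prostaglandin building block) is taken as a purchasable starting material.

**Route**

Step 1
Reactants: 1 (R)-4-[(tert-butyldimethylsilyl)oxy]cyclopent-2-en-1-one; 2 ethyl acetate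
Product: 4 ethyl 2-[(1R,4R)-4-[(tert-butyldimethylsilyl)oxy]-1-hydroxycyclopent-2-en-1-yl]acetate (OH cis to OTBS), via ethyl lithioacetate 3 (not isolated)
Conditions: LiN(SiMe3)2 (1.1 equiv), THF, −78 °C, 30 min; add 1, −78 °C, 1 h; AcOH quench at −78 °C
Reagents that add atoms: none
Why: Kinetic 1,2-aldol addition of the hard lithium ester enolate to the enone carbonyl occurs anti to the C4 silyloxy group, setting the tertiary carbinol (future C12), and the cold quench prevents retro-aldol or drift to the Michael adduct.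

Step 2
Reactants: 4 ethyl 2-[(1R,4R)-4-[(tert-butyldimethylsilyl)oxy]-1-hydroxycyclopent-2-en-1-yl]acetate
Product: 5 ethyl 2-[(1R,4R)-4-[(tert-butyldimethylsilyl)oxy]-1-[(triethylsilyl)oxy]cyclopent-2-en-1-yl]acetate
Conditions: TESOTf, 2,6-lutidine, CH2Cl2, −78 → 0 °C
Reagents that add atoms: triethylsilyl trifluoromethanesulfonate, CC[Si](CC)(CC)OS(=O)(=O)C(F)(F)F
Why: Silyl triflate with a hindered weak base is the standard silylation of a tertiary alcohol and blocks retro-aldol in the basic steps that follow.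

Step 3
Reactants: 5 ethyl 2-[(1R,4R)-4-[(tert-butyldimethylsilyl)oxy]-1-[(triethylsilyl)oxy]cyclopent-2-en-1-yl]acetate
Product: 6 2-[(1S,4R)-4-[(tert-butyldimethylsilyl)oxy]-1-[(triethylsilyl)oxy]cyclopent-2-en-1-yl]ethan-1-ol
Conditions: i-Bu2AlH (2.5 equiv), CH2Cl2, −78 → 0 °C; aq. KNaC4H4O6 work-up
Reagents that add atoms: none
Why: Aluminium hydride reduction of the ester to the primary alcohol leaves the silyl ethers and the ring alkene untouched.

Step 4
Reactants: 6 2-[(1S,4R)-4-[(tert-butyldimethylsilyl)oxy]-1-[(triethylsilyl)oxy]cyclopent-2-en-1-yl]ethan-1-ol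
Product: 7 2-[(1R,4R)-4-[(tert-butyldimethylsilyl)oxy]-1-[(triethylsilyl)oxy]cyclopent-2-en-1-yl]acetaldehyde
Conditions: Dess–Martin periodinane, pyridine, CH2Cl2, 0 °C → rt
Reagents that add atoms: none
Why: Dess–Martin oxidation gives the aldehyde under buffered conditions without over-oxidation or β-elimination of the silyloxy group.

Step 5
Reactants: 7 2-[(1R,4R)-4-[(tert-butyldimethylsilyl)oxy]-1-[(triethylsilyl)oxy]cyclopent-2-en-1-yl]acetaldehyde; 8 hexyltriphenylphosphonium bromide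
Product: 10 (1S,4R)-4-[(tert-butyldimethylsilyl)oxy]-1-[(Z)-oct-2-en-1-yl]-1-[(triethylsilyl)oxy]cyclopent-2-ene, via hexylidenetriphenylphosphorane 9 (not isolated)
Conditions: 8, NaN(SiMe3)2, THF, 0 °C; then 7, −78 °C → rt
Reagents that add atoms: none
Why: Wittig olefination with a salt-free non-stabilised ylide under kinetic control gives the (Z)-alkene (C14=C15) with high selectivity.

Step 6
Reactants: 10 (1S,4R)-4-[(tert-butyldimethylsilyl)oxy]-1-[(Z)-oct-2-en-1-yl]-1-[(triethylsilyl)oxy]cyclopent-2-ene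
Product: 11 (1S,4R)-1-[(Z)-oct-2-en-1-yl]cyclopent-2-ene-1,4-diol (cis-diol)
Conditions: n-Bu4NF (3 equiv), THF, 0 °C → rt; H2O work-up
Reagents that add atoms: none
Why: Fluoride-mediated desilylation cleaves both silyl ethers, and with no carbonyl present the tertiary carbinol cannot racemise.

Step 7
Reactants: 11 (1S,4R)-1-[(Z)-oct-2-en-1-yl]cyclopent-2-ene-1,4-diol
Product: 12 (S)-4-hydroxy-4-[(Z)-oct-2-en-1-yl]cyclopent-2-en-1-one
Conditions: activated MnO2 (15 equiv), CH2Cl2, rt
Reagents that add atoms: none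
Why: MnO2 allylic oxidation acts only on the secondary allylic alcohol, completing the 1,4-carbonyl transposition so that the centre set in step 1 becomes C4 of the new enone.

Step 8
Reactants: 12 (S)-4-hydroxy-4-[(Z)-oct-2-en-1-yl]cyclopent-2-en-1-one
Product: 13 (S)-4-[(tert-butyldimethylsilyl)oxy]-4-[(Z)-oct-2-en-1-yl]cyclopent-2-en-1-one
Conditions: TBSOTf, 2,6-lutidine, CH2Cl2, −78 → 0 °C
Reagents that add atoms: tert-butyldimethylsilyl trifluoromethanesulfonate, CC(C)(C)[Si](C)(C)OS(=O)(=O)C(F)(F)F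
Why: Silyl triflate silylation with a weak base never generates the tertiary alkoxide, so retro-aldol racemisation is avoided and the carbinol is protected for the basic and acidic steps ahead.

Step 9
Reactants: 13 (S)-4-[(tert-butyldimethylsilyl)oxy]-4-[(Z)-oct-2-en-1-yl]cyclopent-2-en-1-one
Product: 14 (4S)-4-[(tert-butyldimethylsilyl)oxy]-4-[(Z)-oct-2-en-1-yl]-6-oxabicyclo[3.1.0]hexan-2-one (cis-fused epoxide; both epoxide diastereomers are carried on)
Conditions: 30% aq. H2O2, NaOH (0.2 equiv), MeOH, 0 °C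
Reagents that add atoms: hydrogen peroxide, OO
Why: Weitz–Scheffer nucleophilic epoxidation attacks only the electron-poor enone alkene and spares the isolated (Z)-alkene; the epoxide configuration is irrelevant because both carbons become sp2 in step 11.

Step 10
Reactants: 14 (4S)-4-[(tert-butyldimethylsilyl)oxy]-4-[(Z)-oct-2-en-1-yl]-6-oxabicyclo[3.1.0]hexan-2-one
Product: 15 (4S)-4-[(tert-butyldimethylsilyl)oxy]-2-chloro-3-hydroxy-4-[(Z)-oct-2-en-1-yl]cyclopentan-1-one (Cl and OH trans; diastereomer mixture at C2/C3)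
Conditions: HCl (2 M in Et2O, 1.5 equiv), CH2Cl2, −20 → 0 °C
Reagents that add atoms: hydrogen chloride, Cl
Why: Acid-promoted SN2 opening of the α,β-epoxy ketone by chloride takes place at the carbonyl-activated α-carbon (the β-carbon is neopentyl), giving the α-chloro-β-hydroxy ketone.

Step 11
Reactants: 15 (4S)-4-[(tert-butyldimethylsilyl)oxy]-2-chloro-3-hydroxy-4-[(Z)-oct-2-en-1-yl]cyclopentan-1-one
Product: 17 (S)-4-[(tert-butyldimethylsilyl)oxy]-2-chloro-4-[(Z)-oct-2-en-1-yl]cyclopent-2-en-1-one, via chlorohydrin 3-mesylate 16 (not isolated)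
Conditions: MsCl, Et3N (4 equiv), CH2Cl2, −20 °C → rt
Reagents that add atoms: none
Why: Mesylation of the secondary alcohol and E1cB elimination through the acidic α-C–H regenerates the enone with chlorine now at C2 (prostanoid C10).

Step 12
Reactants: 18 hex-5-ynoic acid
Product: 20 7-hydroxyhept-5-ynoic acid, via dilithium hex-5-ynoate acetylide 19 (not isolated)
Conditions: n-BuLi (2.1 equiv), THF, −78 → 0 °C; (CH2O)n, 0 °C → rt; aq. HCl work-up
Reagents that add atoms: formaldehyde (used as paraformaldehyde), C=O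
Why: The carboxylate–acetylide dianion reacts at the far more nucleophilic acetylide carbon in an alkynylation of formaldehyde to give the propargylic alcohol.

Step 13
Reactants: 20 7-hydroxyhept-5-ynoic acid
Product: 21 methyl 7-hydroxyhept-5-ynoate
Conditions: MeOH, H2SO4 (cat.), rt
Reagents that add atoms: methanol, CO
Why: Fischer esterification in methanol as solvent converts the acid to the methyl ester without affecting the alkyne or the primary alcohol.

Step 14
Reactants: 21 methyl 7-hydroxyhept-5-ynoate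
Product: 22 methyl (Z)-7-hydroxyhept-5-enoate
Conditions: H2 (1 atm), Pd/CaCO3 poisoned with Pb(OAc)2 (Lindlar catalyst), quinoline, EtOAc, rt
Reagents that add atoms: none
Why: Lindlar semi-hydrogenation adds hydrogen syn across the alkyne and stops at the (Z)-alkene (C5=C6).

Step 15
Reactants: 22 methyl (Z)-7-hydroxyhept-5-enoate
Product: 23 methyl (Z)-7-oxohept-5-enoate
Conditions: activated MnO2 (15 equiv), CH2Cl2, 0 °C → rt, dark; used at once
Reagents that add atoms: none
Why: MnO2 allylic oxidation gives the enal under neutral conditions that preserve the (Z)-geometry.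

Step 16
Reactants: 17 (S)-4-[(tert-butyldimethylsilyl)oxy]-2-chloro-4-[(Z)-oct-2-en-1-yl]cyclopent-2-en-1-one; 23 methyl (Z)-7-oxohept-5-enoate
Product: 25 methyl (5Z,12S,14Z)-12-[(tert-butyldimethylsilyl)oxy]-10-chloro-7-hydroxy-9-oxoprosta-5,10,14-trienoate (C7/C8 diastereomer mixture), via lithium dienolate of the chloroenone 24 (not isolated)
Conditions: LiN(i-Pr)2 (1.1 equiv), THF, −78 °C, 30 min; then 23 (1.3 equiv), −78 °C, 20 min; AcOH quench at −78 °C
Reagents that add atoms: none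
Why: Kinetic α'-deprotonation gives the cross-conjugated lithium dienolate, which adds 1,2 to the enal in an intermolecular aldol addition forming C7–C8; the two new centres are uncontrolled but are erased in step 17, and C12 is untouched.

Step 17
Reactants: 25 methyl (5Z,12S,14Z)-12-[(tert-butyldimethylsilyl)oxy]-10-chloro-7-hydroxy-9-oxoprosta-5,10,14-trienoate
Product: 27 methyl (5Z,7E,12R,14Z)-12-[(tert-butyldimethylsilyl)oxy]-10-chloro-9-oxoprosta-5,7,10,14-tetraenoate, via aldol 7-mesylate 26 (not isolated)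
Conditions: MsCl, Et3N (5 equiv), CH2Cl2, −20 → 0 °C; chromatography to remove any 7Z isomer
Reagents that add atoms: none
Why: Mesylation and E1cB elimination give the cross-conjugated dienone, with the (7E)-alkylidene expected to predominate as in related 2-alkylidenecyclopentenones, while the 5Z alkene is not involved.

Step 18
Reactants: 27 methyl (5Z,7E,12R,14Z)-12-[(tert-butyldimethylsilyl)oxy]-10-chloro-9-oxoprosta-5,7,10,14-tetraenoate
Product: 28 methyl (5Z,7E,12R,14Z)-10-chloro-12-hydroxy-9-oxoprosta-5,7,10,14-tetraenoate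
Conditions: 48% aq. HF/MeCN (1:19), 0 °C → rt, dark
Reagents that add atoms: none
Why: Fluoride-driven desilylation under mildly acidic, base-free conditions frees the tertiary alcohol without retro-aldol, ester cleavage or dienone isomerisation.

**Compound list**
1 | (R)-4-[(tert-butyldimethylsilyl)oxy]cyclopent-2-en-1-one | CC(C)(C)[Si](C)(C)O[C@H]1C=CC(=O)C1 | starting material
2 | ethyl acetate | CCOC(C)=O | starting material
3 | ethyl lithioacetate (lithium enolate of ethyl acetate) | [Li+].[O-]C(=C)OCC | intermediate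
4 | ethyl 2-[(1R,4R)-4-[(tert-butyldimethylsilyl)oxy]-1-hydroxycyclopent-2-en-1-yl]acetate | CCOC(=O)C[C@@]1(O)C=C[C@H](O[Si](C)(C)C(C)(C)C)C1 | intermediate
5 | ethyl 2-[(1R,4R)-4-[(tert-butyldimethylsilyl)oxy]-1-[(triethylsilyl)oxy]cyclopent-2-en-1-yl]acetate | CCOC(=O)C[C@@]1(O[Si](CC)(CC)CC)C=C[C@H](O[Si](C)(C)C(C)(C)C)C1 | intermediate
6 | 2-[(1S,4R)-4-[(tert-butyldimethylsilyl)oxy]-1-[(triethylsilyl)oxy]cyclopent-2-en-1-yl]ethan-1-ol | OCC[C@@]1(O[Si](CC)(CC)CC)C=C[C@H](O[Si](C)(C)C(C)(C)C)C1 | intermediate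
7 | 2-[(1R,4R)-4-[(tert-butyldimethylsilyl)oxy]-1-[(triethylsilyl)oxy]cyclopent-2-en-1-yl]acetaldehyde | O=CC[C@@]1(O[Si](CC)(CC)CC)C=C[C@H](O[Si](C)(C)C(C)(C)C)C1 | intermediate
8 | hexyltriphenylphosphonium bromide | CCCCCC[P+](c1ccccc1)(c1ccccc1)c1ccccc1.[Br-] | starting material
9 | hexylidenetriphenylphosphorane | CCCCCC=P(c1ccccc1)(c1ccccc1)c1ccccc1 | intermediate
10 | (1S,4R)-4-[(tert-butyldimethylsilyl)oxy]-1-[(Z)-oct-2-en-1-yl]-1-[(triethylsilyl)oxy]cyclopent-2-ene | CCCCC/C=C\C[C@@]1(O[Si](CC)(CC)CC)C=C[C@H](O[Si](C)(C)C(C)(C)C)C1 | intermediate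
11 | (1S,4R)-1-[(Z)-oct-2-en-1-yl]cyclopent-2-ene-1,4-diol | CCCCC/C=C\C[C@@]1(O)C=C[C@H](O)C1 | intermediate
12 | (S)-4-hydroxy-4-[(Z)-oct-2-en-1-yl]cyclopent-2-en-1-one | CCCCC/C=C\C[C@@]1(O)C=CC(=O)C1 | intermediate
13 | (S)-4-[(tert-butyldimethylsilyl)oxy]-4-[(Z)-oct-2-en-1-yl]cyclopent-2-en-1-one | CCCCC/C=C\C[C@@]1(O[Si](C)(C)C(C)(C)C)C=CC(=O)C1 | intermediate
14 | (4S)-4-[(tert-butyldimethylsilyl)oxy]-4-[(Z)-oct-2-en-1-yl]-6-oxabicyclo[3.1.0]hexan-2-one (epoxide centres left open: both cis-fused diastereomers converge) | CCCCC/C=C\C[C@@]1(O[Si](C)(C)C(C)(C)C)C2OC2C(=O)C1 | intermediate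
15 | (4S)-4-[(tert-butyldimethylsilyl)oxy]-2-chloro-3-hydroxy-4-[(Z)-oct-2-en-1-yl]cyclopentan-1-one (2,3-trans; C2/C3 left open, both converge) | CCCCC/C=C\C[C@@]1(O[Si](C)(C)C(C)(C)C)C(O)C(Cl)C(=O)C1 | intermediate
16 | 3-O-methanesulfonate of 15 | CCCCC/C=C\C[C@@]1(O[Si](C)(C)C(C)(C)C)C(OS(C)(=O)=O)C(Cl)C(=O)C1 | intermediate
17 | (S)-4-[(tert-butyldimethylsilyl)oxy]-2-chloro-4-[(Z)-oct-2-en-1-yl]cyclopent-2-en-1-one | CCCCC/C=C\C[C@@]1(O[Si](C)(C)C(C)(C)C)C=C(Cl)C(=O)C1 | intermediate
18 | hex-5-ynoic acid | C#CCCCC(=O)O | starting material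
19 | dilithium hex-5-ynoate acetylide | [Li+].[Li+].[C-]#CCCCC(=O)[O-] | intermediate
20 | 7-hydroxyhept-5-ynoic acid | OCC#CCCCC(=O)O | intermediate
21 | methyl 7-hydroxyhept-5-ynoate | COC(=O)CCCC#CCO | intermediate
22 | methyl (Z)-7-hydroxyhept-5-enoate | COC(=O)CCC/C=C\CO | intermediate
23 | methyl (Z)-7-oxohept-5-enoate | COC(=O)CCC/C=C\C=O | intermediate
24 | lithium (3S)-3-[(tert-butyldimethylsilyl)oxy]-5-chloro-3-[(Z)-oct-2-en-1-yl]cyclopenta-1,4-dien-1-olate (lithium dienolate of 17) | CCCCC/C=C\C[C@@]1(O[Si](C)(C)C(C)(C)C)C=C(Cl)C([O-])=C1.[Li+] | intermediate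
25 | methyl (5Z,12S,14Z)-12-[(tert-butyldimethylsilyl)oxy]-10-chloro-7-hydroxy-9-oxoprosta-5,10,14-trienoate (C7 and C8 left open: mixture, both erased in step 17) | CCCCC/C=C\C[C@@]1(O[Si](C)(C)C(C)(C)C)C=C(Cl)C(=O)C1C(O)/C=C\CCCC(=O)OC | intermediate
26 | 7-O-methanesulfonate of 25 | CCCCC/C=C\C[C@@]1(O[Si](C)(C)C(C)(C)C)C=C(Cl)C(=O)C1C(OS(C)(=O)=O)/C=C\CCCC(=O)OC | intermediate
27 | methyl (5Z,7E,12R,14Z)-12-[(tert-butyldimethylsilyl)oxy]-10-chloro-9-oxoprosta-5,7,10,14-tetraenoate | CCCCC/C=C\C[C@@]1(O[Si](C)(C)C(C)(C)C)C=C(Cl)C(=O)/C1=C/C=C\CCCC(=O)OC | intermediate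
28 | methyl (5Z,7E,12R,14Z)-10-chloro-12-hydroxy-9-oxoprosta-5,7,10,14-tetraenoate (chlorovulone I) | CCCCC/C=C\C[C@@]1(O)C=C(Cl)C(=O)/C1=C/C=C\CCCC(=O)OC | target

**Step count and risks**

Total steps: 18 (steps 1–11 ring branch, steps 12–15 aldehyde branch, steps 16–18 after coupling). Longest linear sequence: 14 steps (1–11, then 16–18, from compound 1).

Most likely to fail:

Step 9 (nucleophilic epoxidation of the hindered enone 13; the β-carbon is next to the quaternary silyloxy centre). Fallback, setting out from 11 and returning at 17: the epoxide is installed before the ketone exists, under hydroxyl direction instead of by conjugate attack. Diol 11 is treated with VO(acac)2 (cat.) and t-BuOOH in CH2Cl2 (0 °C → rt); the ring alkene, allylic to two cis hydroxyls, reacts far faster than the homoallylic side-chain alkene and gives all-cis 2-[(Z)-oct-2-en-1-yl]-6-oxabicyclo[3.1.0]hexane-2,4-diol F1. Dess–Martin oxidation of the secondary alcohol gives 4-hydroxy-4-[(Z)-oct-2-en-1-yl]-6-oxabicyclo[3.1.0]hexan-2-one F2. HCl in Et2O/CH2Cl2 opens it at the α-carbon to 2-chloro-3,4-dihydroxy-4-[(Z)-oct-2-en-1-yl]cyclopentan-1-one F3. MsCl/Et3N reacts only at the secondary hydroxyl to give the 3-O-methanesulfonate of the chlorohydrin F4, which eliminates in the flask to (S)-2-chloro-4-hydroxy-4-[(Z)-oct-2-en-1-yl]cyclopent-2-en-1-one F5. TBSOTf/2,6-lutidine then gives 17. The free tertiary alcohol meets only acid or amine bases, never an alkoxide base, so retro-aldol racemisation is avoided.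

Step 16 (lithium dienolate aldol; risks are dienolate decomposition, retro-aldol and isomerisation or conjugate addition of the sensitive Z-enal). Fallback, setting out from 17 and returning at 25: a Lewis-acid Mukaiyama aldol instead of the lithium enolate. Enone 17 is converted with TMSOTf/Et3N (CH2Cl2, 0 °C) into (3S)-3-[(tert-butyldimethylsilyl)oxy]-5-chloro-3-[(Z)-oct-2-en-1-yl]-1-(trimethylsilyloxy)cyclopenta-1,4-diene F6, which is combined with 23 and BF3·OEt2 in CH2Cl2 at −78 °C; aqueous work-up gives 25.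

Step 17 (E/Z outcome at C7=C8 next to the bulky C12 silyl ether, and integrity of the 5Z alkene). Fallback, setting out from 25 and returning at 28: the silyl group is removed before the elimination so that the small free hydroxyl, not OTBS, flanks the forming alkylidene. Aldol 25 is desilylated with aq. HF/MeCN to methyl (5Z,12S,14Z)-10-chloro-7,12-dihydroxy-9-oxoprosta-5,10,14-trienoate F7. MsCl/Et3N at −20 °C sulfonylates only the secondary allylic hydroxyl, giving the 7-O-methanesulfonate of the diol F8, which undergoes E1cB elimination in the flask directly to 28.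

**Further compounds**
F1 | step 9 | all-cis 2-[(Z)-oct-2-en-1-yl]-6-oxabicyclo[3.1.0]hexane-2,4-diol (epoxide syn to both hydroxyls) | CCCCC/C=C\C[C@@]1(O)[C@@H]2O[C@@H]2[C@H](O)C1
F2 | step 9 | 4-hydroxy-4-[(Z)-oct-2-en-1-yl]-6-oxabicyclo[3.1.0]hexan-2-one (epoxide syn to the hydroxyl) | CCCCC/C=C\C[C@@]1(O)[C@@H]2O[C@@H]2C(=O)C1
F3 | step 9 | 2-chloro-3,4-dihydroxy-4-[(Z)-oct-2-en-1-yl]cyclopentan-1-one (Cl trans to both hydroxyls) | CCCCC/C=C\C[C@@]1(O)[C@H](O)[C@@H](Cl)C(=O)C1
F4 | step 9 | 3-O-methanesulfonate of F3 | CCCCC/C=C\C[C@@]1(O)[C@H](OS(C)(=O)=O)[C@@H](Cl)C(=O)C1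
F5 | step 9 | (S)-2-chloro-4-hydroxy-4-[(Z)-oct-2-en-1-yl]cyclopent-2-en-1-one | CCCCC/C=C\C[C@@]1(O)C=C(Cl)C(=O)C1
F6 | step 16 | (3S)-3-[(tert-butyldimethylsilyl)oxy]-5-chloro-3-[(Z)-oct-2-en-1-yl]-1-(trimethylsilyloxy)cyclopenta-1,4-diene | CCCCC/C=C\C[C@@]1(O[Si](C)(C)C(C)(C)C)C=C(Cl)C(O[Si](C)(C)C)=C1
F7 | step 17 | methyl (5Z,12S,14Z)-10-chloro-7,12-dihydroxy-9-oxoprosta-5,10,14-trienoate (C7/C8 mixture) | CCCCC/C=C\C[C@@]1(O)C=C(Cl)C(=O)C1C(O)/C=C\CCCC(=O)OC
F8 | step 17 | 7-O-methanesulfonate of F7 | CCCCC/C=C\C[C@@]1(O)C=C(Cl)C(=O)C1C(OS(C)(=O)=O)/C=C\CCCC(=O)OC
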